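**Retrosynthetic overview**
1. Enabling feature: in the cyclohex-2-enone ring the tertiary C6–OH lies 1,4 to the enone β-carbon C3, with the C1 ketone next to C6. A C3–O–C6 oxygen bridge therefore turns the ring into a 7-oxabicyclo[2.2.1]heptan-2-one, the hydrolysed [4+2] adduct of a 2-alkyl-3-methoxyfuran (furan O = 6-OH oxygen, C–OMe = C1).
2. Key disconnection: C5–C6 and C3–C4 together, by an enantioselective Diels–Alder reaction of the furan (dearomatised) with 3-acryloyloxazolidin-2-one under a bis(oxazoline) complex of divalent copper. This builds the only ring and fixes the quaternary carbinol C6.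
3. C4–OH: the acyl group on C4 is exchanged for OH by decarboxylative borylation/oxidation on the convex face of the bicycle (cis to the bridge oxygen). Silyl-triflate-induced β-elimination of the bridge then unveils enone and tertiary alcohol.
4. Furan: C2-lithiated 3-methoxyfuran opens (S)-2-[(Z)-pentadec-8-enyl]oxirane (C2' from (S)-epichlorohydrin, (Z)-alkene by Lindlar semihydrogenation).
5. Ring order: the carbocycle is formed in step 7 inside the temporary oxygen-bridged bicycle; the bridge is opened in step 11.

Key step: step 7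

Assumption: the target is read as (4S,6R) in the ring (4-OH and 6-OH cis) and (2'S,10'Z) in the side chain. The sense of induction in step 7 is taken from the square-planar chelate model of this catalyst family and would have to be confirmed on the first adduct.
Locants used for the bicycles: C1 = bridgehead carrying the side chain (C6 of the target), C2 = carbonyl or enol-ether carbon (C1), C3 (C2), C4 = bridgehead CH (C3), C5 (C4), C6 = CH2 (C5), O7 = bridge (the 6-OH oxygen).
Abbreviations: TBS = tert-butyldimethylsilyl, TMS = trimethylsilyl, t-Bu-box = 2,2'-(propane-2,2-diyl)bis[(4R)-4-tert-butyl-4,5-dihydro-1,3-oxazole], B2cat2 = bis(catecholato)diboron, DMAc = N,N-dimethylacetamide, DIC = N,N'-diisopropylcarbodiimide.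

**Step 1**
Reactants: 1 oct-1-yne; 2 1-bromo-6-chlorohexane
Product: 4 1-chlorotetradec-7-yne, via oct-1-ynyllithium 3 (not isolated)
Conditions: n-BuLi, THF, −78 → 0 °C; then 2, DMPU, 0 °C → rt
Reagents that add atoms: none
Why: Acetylide alkylation (SN2) should occur at the bromide far faster than at the chloride, which is kept as the later Grignard handle.

**Step 2**
Reactants: 4 1-chlorotetradec-7-yne
Product: 5 (Z)-1-chlorotetradec-7-ene
Conditions: H2 (1 atm), Pd/CaCO3 poisoned with Pb(OAc)2 (Lindlar catalyst), quinoline, hexane, rt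
Reagents that add atoms: none
Why: Lindlar semihydrogenation adds H2 syn on the poisoned palladium surface and so sets the (Z)-alkene; the primary chloride is inert.

**Step 3**
Reactants: 5 (Z)-1-chlorotetradec-7-ene; 6 (S)-epichlorohydrin
Product: 9 (S)-2-[(Z)-pentadec-8-en-1-yl]oxirane, via Grignard reagent 7 (not isolated), via chlorohydrin 8 (not isolated)
Conditions: Mg, I2 (cat.), THF, reflux; then CuI (10 mol%), 6, THF, −40 → −20 °C; 1 M HCl; then NaOH, MeOH/Et2O, 0 °C → rt (crude chlorohydrin)
Reagents that add atoms: none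
Why: Copper-catalysed Grignard opening of the epoxide at its CH2 terminus, then intramolecular Williamson closure of the chlorohydrin, relays the untouched (S) centre of epichlorohydrin into the (S)-alkyloxirane.

**Step 4**
Reactants: 10 3-bromofuran
Product: 11 3-methoxyfuran
Conditions: NaOMe, CuBr (10 mol%), MeOH/NMP, 110 °C (sealed tube); distillation
Reagents that add atoms: sodium methoxide, C[O-].[Na+]
Why: Ullmann-type copper-catalysed methoxylation of a heteroaryl bromide is well established for 3-bromofuran and 3-bromothiophene.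

**Step 5**
Reactants: 11 3-methoxyfuran; 9 (S)-2-[(Z)-pentadec-8-en-1-yl]oxirane
Product: 13 (2S,10Z)-1-(3-methoxyfuran-2-yl)heptadec-10-en-2-ol, via 2-lithio-3-methoxyfuran 12 (not isolated)
Conditions: n-BuLi, THF, −78 → 0 °C; then BF3·OEt2, 9, −78 °C; then H2O
Reagents that add atoms: none
Why: Directed lithiation of 3-methoxyfuran should occur at C2 (between ring O and OMe), and BF3-assisted SN2 opening of the terminal epoxide at CH2 leaves the carbinol centre (S).

**Step 6**
Reactants: 13 (2S,10Z)-1-(3-methoxyfuran-2-yl)heptadec-10-en-2-ol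
Product: 14 tert-butyl{[(2S,10Z)-1-(3-methoxyfuran-2-yl)heptadec-10-en-2-yl]oxy}dimethylsilane
Conditions: TBSCl, imidazole, DMF, rt
Reagents that add atoms: tert-butyldimethylsilyl chloride, CC(C)(C)[Si](C)(C)Cl
Why: Standard base-only silylation of the secondary alcohol spares the acid-labile alkoxyfuran and masks the hydroxyl so that it cannot trap the oxocarbenium stage of step 7.

**Step 7**
Reactants: 14 tert-butyl{[(2S,10Z)-1-(3-methoxyfuran-2-yl)heptadec-10-en-2-yl]oxy}dimethylsilane; 15 3-acryloyloxazolidin-2-one
Product: 17 3-{[(1S,4R,5R)-1-{(2S,10Z)-2-[(tert-butyldimethylsilyl)oxy]heptadec-10-en-1-yl}-2-oxo-7-oxabicyclo[2.2.1]hept-5-yl]carbonyl}oxazolidin-2-one (acyl endo), via enol ether cycloadduct 16 (not isolated)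
Conditions: [Cu((R,R)-t-Bu-box)](SbF6)2 (10 mol%, from CuCl2, ligand and AgSbF6), 4 Å MS, CH2Cl2, −78 → −40 °C; then 0.5 M aq. HCl, THF, 0 °C
Reagents that add atoms: water, O
Why: The bis(oxazoline) complex of divalent copper binds the acrylimide as a square-planar chelate (s-cis enone), and the furan should add in a concerted but highly asynchronous [4+2] (first bond from furan C2 to the CH2 terminus, Mukaiyama–Michael-like, then collapse at furan C5), after which the strained enol ether is hydrolysed to the stable ketone. The closest known reaction types are the enantioselective Diels–Alder reaction of furan itself with this dienophile under the same catalyst family and the thermal Diels–Alder reactions of 3-alkoxyfurans. The only ring closed is the six-membered carbocycle, closed by intermolecular suprafacial [4+2] cycloaddition across furan C2/C5, the furan oxygen becoming the one-atom bridge. The new stereocentres C1 and C4 (bridgeheads) and C5 are controlled by the catalyst: the tert-butyl groups of the (R,R) ligand should leave the Si face of the acrylimide α-carbon open, and the endo mode couples that face to the (1S,4R) bridgeheads, while C5 is erased in step 10. Regioselectivity (CH2 to the alkyl-bearing C2, acyl-bearing carbon to C5) is secured by the 3-methoxy group, which makes C2 the nucleophilic enol-ether terminus ("para" orientation). The step needs endo/exo and facial selectivity above all, because an exo adduct formed on the same dienophile face would carry the opposite bridgeheads; it is a diastereomer of 17 and should be removable by chromatography.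

**Step 8**
Reactants: 17 (endo imide ketone)
Product: 19 (1S,4R,5R)-1-{(2S,10Z)-2-[(tert-butyldimethylsilyl)oxy]heptadec-10-en-1-yl}-2-oxo-7-oxabicyclo[2.2.1]heptane-5-carboxylic acid, via peroxy acid 18 (not isolated)
Conditions: LiOH·H2O, 30% H2O2, THF/H2O, 0 °C; then aq. Na2SO3; then 1 M HCl (pH 3)
Reagents that add atoms: hydrogen peroxide, OO
Why: Hydroperoxide cleavage of an N-acyloxazolidinone attacks the exocyclic carbonyl selectively, and the bicyclic ketone, which needs strong base or a silyl triflate to open, should survive at 0 °C.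

**Step 9**
Reactants: 19 (bicyclic keto acid)
Product: 20 1,3-dioxoisoindolin-2-yl (1S,4R,5R)-1-{(2S,10Z)-2-[(tert-butyldimethylsilyl)oxy]heptadec-10-en-1-yl}-2-oxo-7-oxabicyclo[2.2.1]heptane-5-carboxylate
Conditions: N-hydroxyphthalimide, DIC, DMAP (5 mol%), CH2Cl2, 0 °C → rt
Reagents that add atoms: N-hydroxyphthalimide, O=C1N(O)C(=O)c2ccccc12
Why: Carbodiimide esterification gives the redox-active N-acyloxyphthalimide needed for radical decarboxylation.

**Step 10**
Reactants: 20 (redox-active ester)
Product: 22 (1S,4R,5S)-1-{(2S,10Z)-2-[(tert-butyldimethylsilyl)oxy]heptadec-10-en-1-yl}-5-hydroxy-7-oxabicyclo[2.2.1]heptan-2-one (5-OH exo), via catechol boronate 21 (not isolated)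
Conditions: B2cat2, DMAc, blue LEDs (450 nm), rt; then 30% H2O2, pH 7 phosphate buffer, THF, 0 °C
Reagents that add atoms: hydrogen peroxide, OO (oxygen of the new hydroxyl); bis(catecholato)diboron, B1(Oc2ccccc2O1)B1Oc2ccccc2O1 (boron of 21 only)
Why: Photoinduced decarboxylative borylation followed by stereoretentive C–B oxidation should trap the secondary C5 radical on the convex exo face of the bicyclo[2.2.1] frame (syn to the oxygen bridge), which sets the carbinol centre whatever the configuration of the acid, and it involves no thiyl radicals that would isomerise the (Z)-alkene.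

**Step 11**
Reactants: 22 (exo alcohol)
Product: 23 (4S,6R)-6-{(2S,10Z)-2-[(tert-butyldimethylsilyl)oxy]heptadec-10-en-1-yl}-4,6-bis[(trimethylsilyl)oxy]cyclohex-2-en-1-one
Conditions: TMSOTf (2.5 equiv), Et3N (4 equiv), CH2Cl2, −78 → 0 °C
Reagents that add atoms: trimethylsilyl trifluoromethanesulfonate, C[Si](C)(C)OS(=O)(=O)C(F)(F)F
Why: Silyl-triflate/amine-induced opening of 7-oxabicyclo[2.2.1]heptan-2-ones (soft enolisation towards C3, then silyl-assisted β-elimination of the bridge oxygen from C4) is the established route to 6-silyloxycyclohex-2-enones; the C1–O bond is not broken, so the quaternary carbinol keeps its configuration.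

**Step 12**
Reactants: 23 (silylated enone)
Product: 24 (4S,6R)-4,6-dihydroxy-6-[(2S,10Z)-2-hydroxyheptadec-10-en-1-yl]cyclohex-2-en-1-one
Conditions: HF·pyridine, pyridine, THF, 0 °C → rt
Reagents that add atoms: none
Why: Pyridine-buffered fluoride desilylation should remove both trimethylsilyl ethers and the secondary tert-butyldimethylsilyl ether without acid-induced dehydration or base-induced γ-deprotonation of the 4-hydroxyenone.

**Compound list**
1 | oct-1-yne | C#CCCCCCC | starting material
2 | 1-bromo-6-chlorohexane | BrCCCCCCCl | starting material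
3 | oct-1-ynyllithium | [Li]C#CCCCCCC | intermediate
4 | 1-chlorotetradec-7-yne | CCCCCCC#CCCCCCCCl | intermediate
5 | (Z)-1-chlorotetradec-7-ene | CCCCCC/C=C\CCCCCCCl | intermediate
6 | (S)-epichlorohydrin | ClC[C@@H]1CO1 | starting material
7 | (Z)-tetradec-7-enylmagnesium chloride | CCCCCC/C=C\CCCCCC[Mg]Cl | intermediate
8 | (2S,10Z)-1-chloroheptadec-10-en-2-ol | CCCCCC/C=C\CCCCCCC[C@H](O)CCl | intermediate
9 | (S)-2-[(Z)-pentadec-8-en-1-yl]oxirane | CCCCCC/C=C\CCCCCCC[C@H]1CO1 | intermediate
10 | 3-bromofuran | Brc1ccoc1 | starting material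
11 | 3-methoxyfuran | COc1ccoc1 | intermediate
12 | 2-lithio-3-methoxyfuran | COc1ccoc1[Li] | intermediate
13 | (2S,10Z)-1-(3-methoxyfuran-2-yl)heptadec-10-en-2-ol | CCCCCC/C=C\CCCCCCC[C@H](O)Cc1occc1OC | intermediate
14 | tert-butyl{[(2S,10Z)-1-(3-methoxyfuran-2-yl)heptadec-10-en-2-yl]oxy}dimethylsilane | CCCCCC/C=C\CCCCCCC[C@H](O[Si](C)(C)C(C)(C)C)Cc1occc1OC | intermediate
15 | 3-acryloyloxazolidin-2-one | C=CC(=O)N1CCOC1=O | starting material
16 | enol ether cycloadduct: (1S,4R,5R)-2-methoxy-7-oxabicyclo[2.2.1]hept-2-ene with the side chain on C1 and the endo acyloxazolidinone on C5 | CCCCCC/C=C\CCCCCCC[C@H](O[Si](C)(C)C(C)(C)C)C[C@@]12C[C@@H](C(=O)N3CCOC3=O)[C@H](O2)C=C1OC | intermediate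
17 | 3-{[(1S,4R,5R)-1-{(2S,10Z)-2-[(tert-butyldimethylsilyl)oxy]heptadec-10-en-1-yl}-2-oxo-7-oxabicyclo[2.2.1]hept-5-yl]carbonyl}oxazolidin-2-one | CCCCCC/C=C\CCCCCCC[C@H](O[Si](C)(C)C(C)(C)C)C[C@@]12C[C@@H](C(=O)N3CCOC3=O)[C@H](O2)CC1=O | intermediate
18 | peroxy acid corresponding to 19 | CCCCCC/C=C\CCCCCCC[C@H](O[Si](C)(C)C(C)(C)C)C[C@@]12C[C@@H](C(=O)OO)[C@H](O2)CC1=O | intermediate
19 | (1S,4R,5R)-1-{(2S,10Z)-2-[(tert-butyldimethylsilyl)oxy]heptadec-10-en-1-yl}-2-oxo-7-oxabicyclo[2.2.1]heptane-5-carboxylic acid | CCCCCC/C=C\CCCCCCC[C@H](O[Si](C)(C)C(C)(C)C)C[C@@]12C[C@@H](C(=O)O)[C@H](O2)CC1=O | intermediate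
20 | 1,3-dioxoisoindolin-2-yl ester of 19 | CCCCCC/C=C\CCCCCCC[C@H](O[Si](C)(C)C(C)(C)C)C[C@@]12C[C@@H](C(=O)ON3C(=O)c4ccccc4C3=O)[C@H](O2)CC1=O | intermediate
21 | exo-5-(1,3,2-benzodioxaborol-2-yl) bicyclic ketone | CCCCCC/C=C\CCCCCCC[C@H](O[Si](C)(C)C(C)(C)C)C[C@@]12C[C@H](B3Oc4ccccc4O3)[C@H](O2)CC1=O | intermediate
22 | (1S,4R,5S)-1-{(2S,10Z)-2-[(tert-butyldimethylsilyl)oxy]heptadec-10-en-1-yl}-5-hydroxy-7-oxabicyclo[2.2.1]heptan-2-one | CCCCCC/C=C\CCCCCCC[C@H](O[Si](C)(C)C(C)(C)C)C[C@@]12C[C@H](O)[C@H](O2)CC1=O | intermediate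
23 | (4S,6R)-6-{(2S,10Z)-2-[(tert-butyldimethylsilyl)oxy]heptadec-10-en-1-yl}-4,6-bis[(trimethylsilyl)oxy]cyclohex-2-en-1-one | CCCCCC/C=C\CCCCCCC[C@H](O[Si](C)(C)C(C)(C)C)C[C@@]1(O[Si](C)(C)C)C[C@H](O[Si](C)(C)C)C=CC1=O | intermediate
24 | (4S,6R)-4,6-dihydroxy-6-[(2S,10Z)-2-hydroxyheptadec-10-en-1-yl]cyclohex-2-en-1-one | CCCCCC/C=C\CCCCCCC[C@H](O)C[C@@]1(O)C[C@H](O)C=CC1=O | target

**Step count**
Total: 12 steps. Longest linear sequence: 11 steps (steps 1–3 and 5–12; step 4 is a one-step branch).

**Steps most likely to fail**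

Step 7. The processes that may go wrong are:
- poor endo/exo or facial discrimination, which would deliver the C1-epimeric series;
- diversion of the activated acrylimide into conjugate (Friedel–Crafts-type) addition at the free furan C5;
- premature opening of the oxygen bridge of the enol ether adduct.

If only the exo mode dominated, the enantiomeric ligand would be used, since C5 is erased later. Fallback, setting out from 14 and returning at 19: stereocontrol is moved from the catalyst to a covalently bound stoichiometric controller. Compound 14 is combined with commercial (S)-4-benzyl-3-acryloyloxazolidin-2-one (C=CC(=O)N1[C@@H](Cc2ccccc2)COC1=O) and Me2AlCl in CH2Cl2 at −90 °C. By the chelate model the benzyl group should again leave the Si face of the α-carbon open. This should give the enol ether cycloadduct F1, hydrolysed on work-up (0.5 M HCl) to the bicyclic ketone F2, whose diastereomers are separable and assignable. LiOH/H2O2 cleavage then passes through peroxy acid 18 to acid 19.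

Step 10. The processes that may go wrong are:
- incomplete exo selectivity in trapping the C5 radical;
- fragmentation of that radical by C6–C1 scission towards the oxygen- and carbonyl-stabilised C1 radical;
- interference of the diboron reagent with the strained ketone.

Fallback, setting out from 19 and returning at 22: oxygen replaces boron as the radical trap. Acid 19 is irradiated (blue LEDs) with 9-mesityl-10-methylacridinium perchlorate (5 mol%) and 2,6-lutidine under O2 in MeCN (photocatalytic decarboxylative oxygenation). This should give the exo hydroperoxide F3, reduced in the same flask with PPh3 to alcohol 22.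

Step 11. The processes that may go wrong are:
- over-silylation to a dienol ether by γ-deprotonation, followed by loss of the C4 centre or aromatisation;
- incomplete opening of the bridge.

Fallback, setting out from 22 and returning at 24: the order and the mechanism are changed. Compound 22 is first desilylated (HF·pyridine, pyridine, THF) to the bicyclic diol F4. This is then opened by an anionic E1cB elimination with DBU in CH2Cl2 at 0 °C, giving 24 directly.

**Further compounds**
F1 | step 7 | enol ether cycloadduct of 14 with (S)-4-benzyl-3-acryloyloxazolidin-2-one (endo, bridgeheads as in 16) | CCCCCC/C=C\CCCCCCC[C@H](O[Si](C)(C)C(C)(C)C)C[C@@]12C[C@@H](C(=O)N3[C@@H](Cc4ccccc4)COC3=O)[C@H](O2)C=C1OC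
F2 | step 7 | bicyclic ketone from F1: (S)-4-benzyl analogue of 17 | CCCCCC/C=C\CCCCCCC[C@H](O[Si](C)(C)C(C)(C)C)C[C@@]12C[C@@H](C(=O)N3[C@@H](Cc4ccccc4)COC3=O)[C@H](O2)CC1=O
F3 | step 10 | (1S,4R,5S)-5-hydroperoxy analogue of 22 | CCCCCC/C=C\CCCCCCC[C@H](O[Si](C)(C)C(C)(C)C)C[C@@]12C[C@H](OO)[C@H](O2)CC1=O
F4 | step 11 | (1R,4R,5S)-5-hydroxy-1-[(2S,10Z)-2-hydroxyheptadec-10-en-1-yl]-7-oxabicyclo[2.2.1]heptan-2-one | CCCCCC/C=C\CCCCCCC[C@H](O)C[C@@]12C[C@H](O)[C@H](O2)CC1=O
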